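**Strategy.** Everything rests on disconnecting ring A of the flavonol across C8–C8a and C4a–C5. Its carbons C5–C8, carrying OH, H, OMe and OMe in that order, come from a silyl ketene acetal diene made from a 3,4-dimethoxybutenoate. C4a=C8a is the sulfonyl-activated C5=C6 alkene of a monocyclic 4-pyranone that already holds ring B and the protected 3-oxygen. In one operation a polar [4+2] cycloaddition, followed by loss of benzenesulfinic acid and methanol, builds and aromatises ring A with every substituent in place and only the chelated 5-hydroxyl free. The precursor is a 2-aryl-3-benzyloxy-5-phenylsulfonyl-4-pyranone; one hydrogenolysis finishes the synthesis.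

Key step: step 9

Remark: the target is achiral. The alkene geometries of the enaminone and the diene, and the configuration of the transient cycloadduct, are erased on cyclisation or aromatisation, so they are not controlled. All four starting materials are assumed to be purchasable.

Step 1
Reactants: 1 methyl phenyl sulfone; 2 methyl 2-(benzyloxy)acetate
Product: 3 1-(benzyloxy)-3-(phenylsulfonyl)propan-2-one
Conditions: 1, n-BuLi (2.1 equiv), THF, 0 °C; then 2, −78 °C → rt; 1 M HCl
Reagents that add atoms: none
Why: Claisen-type C-acylation of the dilithiated sulfone by the ester, in which the second equivalent of base holds the β-keto sulfone as its enolate so that no second addition occurs.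

Step 2
Reactants: 3 1-(benzyloxy)-3-(phenylsulfonyl)propan-2-one
Product: 4 1-(benzyloxy)-4-(dimethylamino)-3-(phenylsulfonyl)but-3-en-2-one
Conditions: Me2NCH(OMe)2 (1.2 equiv), toluene, rt → 50 °C
Reagents that add atoms: N,N-dimethylformamide dimethyl acetal, COC(OC)N(C)C
Why: Enaminone formation by condensation of an amide acetal with the methylene flanked by C=O and SO2, which is far more acidic than the benzyloxymethyl group and therefore reacts alone.

Step 3
Reactants: 5 2,4-dihydroxy-5-methoxybenzaldehyde
Product: 6 2,4-bis(benzyloxy)-5-methoxybenzaldehyde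
Conditions: BnBr (2.4 equiv), K2CO3, DMF, 60 °C
Reagents that add atoms: benzyl bromide, BrCc1ccccc1
Why: Williamson ether synthesis, with warm DMF and excess halide to alkylate the hydrogen-bonded ortho hydroxyl as well.

Step 4
Reactants: 6 2,4-bis(benzyloxy)-5-methoxybenzaldehyde
Product: 7 2,4-bis(benzyloxy)-5-methoxybenzoic acid
Conditions: NaClO2, NaH2PO4, 2-methyl-2-butene, t-BuOH/THF/H2O, rt
Reagents that add atoms: sodium chlorite, [Na+].[O-]Cl=O
Why: Pinnick oxidation, with the alkene scavenging hypochlorous acid so that the electron-rich ring is not chlorinated and the benzyl ethers are untouched.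

Step 5
Reactants: 7 2,4-bis(benzyloxy)-5-methoxybenzoic acid
Product: 8 2,4-bis(benzyloxy)-5-methoxybenzoyl chloride
Conditions: (COCl)2 (1.3 equiv), DMF (cat.), CH2Cl2, 0 °C → rt; evaporate, use crude
Reagents that add atoms: oxalyl chloride, O=C(Cl)C(=O)Cl
Why: Acid chloride formation through the Vilsmeier-type chloroiminium catalyst under conditions that aryl benzyl ethers tolerate.

Step 6
Reactants: 4 1-(benzyloxy)-4-(dimethylamino)-3-(phenylsulfonyl)but-3-en-2-one; 8 2,4-bis(benzyloxy)-5-methoxybenzoyl chloride
Product: 10 3-(benzyloxy)-2-[2,4-bis(benzyloxy)-5-methoxyphenyl]-5-(phenylsulfonyl)-4H-pyran-4-one, via diketo enaminone 9 (not isolated)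
Conditions: 4, LiN(SiMe3)2 (2.5 equiv), THF, −78 °C; 8, −78 → −20 °C; then 3 M HCl, THF/Et2O, rt
Reagents that add atoms: none
Why: The lithium enolate at the benzyloxymethyl carbon of the vinylogous amide is C-acylated by the aroyl chloride, and on acidification the enol oxygen of the aryl ketone adds to the enamine carbon and expels dimethylamine (addition–elimination, 6-endo closure), which is the established enaminone-anion acylation and cyclisation route to 4-pyranones bearing an acceptor at C3.

Step 7
Reactants: 11 methyl 4-methoxyacetoacetate (methyl 4-methoxy-3-oxobutanoate)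
Product: 13 methyl (2E)-3,4-dimethoxybut-2-enoate, via dimethyl ketal 12 (not isolated)
Conditions: HC(OMe)3 (1.5 equiv), H2SO4 (cat.), rt; then heat to 140 °C with removal of MeOH; vacuum distillation
Reagents that add atoms: trimethyl orthoformate, COC(OC)OC
Why: Acid-catalysed ketalisation of the ketone by the orthoester followed by thermal loss of methanol toward the ester gives the conjugated β-methoxy enoate, the standard O-methylation of a β-keto ester that avoids C-alkylation.

Step 8
Reactants: 13 methyl (2E)-3,4-dimethoxybut-2-enoate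
Product: 14 (1Z,3Z)-1,3,4-trimethoxy-1-(trimethylsilyloxy)buta-1,3-diene
Conditions: LiN(iPr)2 (1.1 equiv), THF, −78 °C; Me3SiCl (1.3 equiv), −78 °C → rt; pentane, filter, bulb-to-bulb distillation
Reagents that add atoms: chlorotrimethylsilane, C[Si](C)(C)Cl
Why: Kinetic γ-deprotonation of the β-methoxy enoate gives the extended lithium dienolate, which the hard silyl chloride traps on oxygen, the standard preparation of Brassard-type 1-alkoxy-1-silyloxy dienes.

Step 9
Reactants: 10 3-(benzyloxy)-2-[2,4-bis(benzyloxy)-5-methoxyphenyl]-5-(phenylsulfonyl)-4H-pyran-4-one; 14 (1Z,3Z)-1,3,4-trimethoxy-1-(trimethylsilyloxy)buta-1,3-diene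
Product: 17 3-(benzyloxy)-2-[2,4-bis(benzyloxy)-5-methoxyphenyl]-5-hydroxy-7,8-dimethoxy-4H-chromen-4-one, via cycloadduct 15 (not isolated), via aryl silyl ether 16 (not isolated)
Conditions: 14 (3 equiv), toluene, 25 → 90 °C, sealed tube; then DBU (2 equiv), THF, rt; then 1 M HCl
Reagents that add atoms: none
Why: Proposed new method: the electron-rich diene 14 should add to the C5=C6 bond of 10 (C4a=C8a in flavone numbering), which is activated by both the C4 carbonyl and the sulfone, in a strongly polarised and possibly stepwise [4+2] process (vinylogous Mukaiyama–Michael attack of the diene γ-carbon on C8a, then closure of the resulting α-sulfonyl enolate carbon C4a onto the ketene acetal carbon), forming C8–C8a and C4a–C5. Ring A is thus closed as a six-membered carbocycle by intermolecular [4+2] annulation, after which adduct 15 loses methanol 1,4 across C5/C8 (ionisation of the mixed ketal assisted by the C7 enol ether, loss of H-8) and benzenesulfinic acid across C4a/C8a with DBU to give arene 16, whose silyl ether is cleaved in dilute acid to leave the 5-hydroxyl hydrogen-bonded to C4=O. The closest known reaction types are the cycloaddition–aromatisation of oxygenated silyl ketene acetal dienes with halo- or sulfinylquinones and the Diels–Alder reactions of 3-sulfonyl- and 3-acylchromones with siloxydienes; what is new is a monocyclic, partly aromatic 4-pyranone as the dienophile. No stereocentre is retained, so facial and endo/exo selectivity are irrelevant. The selectivity needed is regiochemical, and it is secured because the nucleophilic diene terminus (future C8) can only pair with C8a, the unsubstituted β-carbon of both acceptors, while the tetrasubstituted, donor-bearing C2=C3 bond is unreactive. Because the sulfonyl group leaves after activating the alkene, the pyranone acts as an alkyne equivalent and all four substituents of ring A arrive differentiated from the diene.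

Step 10
Reactants: 17 3-(benzyloxy)-2-[2,4-bis(benzyloxy)-5-methoxyphenyl]-5-hydroxy-7,8-dimethoxy-4H-chromen-4-one
Product: 18 3,5-dihydroxy-2-(2,4-dihydroxy-5-methoxyphenyl)-7,8-dimethoxy-4H-chromen-4-one
Conditions: H2 (1 atm), 10% Pd/C, EtOAc/MeOH, rt
Reagents that add atoms: none
Why: Heterogeneous hydrogenolysis cleaves the three benzyl ethers, while the methyl ethers and the tetrasubstituted C2=C3 bond of the flavonol should survive at ambient pressure.

**Compound list**

1 | methyl phenyl sulfone | CS(=O)(=O)c1ccccc1 | starting material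
2 | methyl 2-(benzyloxy)acetate | COC(=O)COCc1ccccc1 | starting material
3 | 1-(benzyloxy)-3-(phenylsulfonyl)propan-2-one | O=C(COCc1ccccc1)CS(=O)(=O)c1ccccc1 | intermediate
4 | 1-(benzyloxy)-4-(dimethylamino)-3-(phenylsulfonyl)but-3-en-2-one (alkene geometry not controlled) | CN(C)C=C(C(=O)COCc1ccccc1)S(=O)(=O)c1ccccc1 | intermediate
5 | 2,4-dihydroxy-5-methoxybenzaldehyde | COc1cc(C=O)c(O)cc1O | starting material
6 | 2,4-bis(benzyloxy)-5-methoxybenzaldehyde | COc1cc(C=O)c(OCc2ccccc2)cc1OCc1ccccc1 | intermediate
7 | 2,4-bis(benzyloxy)-5-methoxybenzoic acid | COc1cc(C(=O)O)c(OCc2ccccc2)cc1OCc1ccccc1 | intermediate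
8 | 2,4-bis(benzyloxy)-5-methoxybenzoyl chloride | COc1cc(C(=O)Cl)c(OCc2ccccc2)cc1OCc1ccccc1 | intermediate
9 | 1-[2,4-bis(benzyloxy)-5-methoxyphenyl]-2-(benzyloxy)-5-(dimethylamino)-4-(phenylsulfonyl)pent-4-ene-1,3-dione (racemic, enolisable; not isolated) | CN(C)C=C(C(=O)C(OCc1ccccc1)C(=O)c1cc(OC)c(OCc2ccccc2)cc1OCc1ccccc1)S(=O)(=O)c1ccccc1 | intermediate
10 | 3-(benzyloxy)-2-[2,4-bis(benzyloxy)-5-methoxyphenyl]-5-(phenylsulfonyl)-4H-pyran-4-one | COc1cc(-c2occ(S(=O)(=O)c3ccccc3)c(=O)c2OCc2ccccc2)c(OCc2ccccc2)cc1OCc1ccccc1 | intermediate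
11 | methyl 4-methoxyacetoacetate | COCC(=O)CC(=O)OC | starting material
12 | methyl 3,3,4-trimethoxybutanoate (not isolated) | COCC(OC)(OC)CC(=O)OC | intermediate
13 | methyl (2E)-3,4-dimethoxybut-2-enoate | CO/C(COC)=C/C(=O)OC | intermediate
14 | (1Z,3Z)-1,3,4-trimethoxy-1-(trimethylsilyloxy)buta-1,3-diene | CO/C=C(OC)/C=C(/OC)O[Si](C)(C)C | intermediate
15 | 3-(benzyloxy)-2-[2,4-bis(benzyloxy)-5-methoxyphenyl]-5,7,8-trimethoxy-4a-(phenylsulfonyl)-5-(trimethylsilyloxy)-4a,5,8,8a-tetrahydro-4H-chromen-4-one (racemic diastereomer mixture; not isolated) | COc1cc(C2=C(OCc3ccccc3)C(=O)C3(S(=O)(=O)c4ccccc4)C(OC)(O[Si](C)(C)C)C=C(OC)C(OC)C3O2)c(OCc2ccccc2)cc1OCc1ccccc1 | intermediate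
16 | 3-(benzyloxy)-2-[2,4-bis(benzyloxy)-5-methoxyphenyl]-7,8-dimethoxy-5-(trimethylsilyloxy)-4H-chromen-4-one (not isolated) | COc1cc(-c2oc3c(OC)c(OC)cc(O[Si](C)(C)C)c3c(=O)c2OCc2ccccc2)c(OCc2ccccc2)cc1OCc1ccccc1 | intermediate
17 | 3-(benzyloxy)-2-[2,4-bis(benzyloxy)-5-methoxyphenyl]-5-hydroxy-7,8-dimethoxy-4H-chromen-4-one | COc1cc(-c2oc3c(OC)c(OC)cc(O)c3c(=O)c2OCc2ccccc2)c(OCc2ccccc2)cc1OCc1ccccc1 | intermediate
18 | 3,5-dihydroxy-2-(2,4-dihydroxy-5-methoxyphenyl)-7,8-dimethoxy-4H-chromen-4-one | COc1cc(-c2oc3c(OC)c(OC)cc(O)c3c(=O)c2O)c(O)cc1O | target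

**Totals.** Total step count: 10. Longest linear sequence: 6 steps (steps 3, 4, 5, 6, 9, 10).

**Steps most likely to fail**

Step 9. The weakly dienophilic, partly aromatic pyranone may not react before the diene decomposes. Alternatively the diene may add only as a Michael donor, after which the α-sulfonyl enolate may expel the ring oxygen and open the pyranone instead of closing onto the ketene acetal carbon. The fallback is a classical flavonol synthesis that sets out from aldehyde 6 and comes back to the route at target 18. Claisen–Schmidt condensation of 6 with commercial 1-(2-hydroxy-3,4,6-trimethoxyphenyl)ethanone (CC(=O)c1c(O)c(OC)c(OC)cc1OC; KOH, EtOH, rt) should give (E)-3-[2,4-bis(benzyloxy)-5-methoxyphenyl]-1-(2-hydroxy-3,4,6-trimethoxyphenyl)prop-2-en-1-one F1. Oxidative cyclisation with catalytic I2 in DMSO at 130 °C should give 2-[2,4-bis(benzyloxy)-5-methoxyphenyl]-5,7,8-trimethoxy-4H-chromen-4-one F2. This is preferred to the Algar–Flynn–Oyamada reaction, which tends to divert 6'-substituted chalcones to aurones. Epoxidation of C2=C3 with dimethyldioxirane and opening with catalytic TsOH should install the 3-hydroxyl, giving 2-[2,4-bis(benzyloxy)-5-methoxyphenyl]-3-hydroxy-5,7,8-trimethoxy-4H-chromen-4-one F3. BCl3 with pentamethylbenzene in CH2Cl2 (−78 °C → rt) should then remove both benzyl ethers and the carbonyl-chelated 5-O-methyl group, leaving the unchelated methyl ethers and arriving at 18.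

Step 6. The enolate may be acylated on oxygen, or the hindered, electron-rich aroyl chloride may acylate it incompletely while the more acidic product quenches remaining enolate. The fallback replaces acylation by aldol addition and oxidation. It sets out from enaminone 4 and aldehyde 6 (steps 4 and 5 are then not needed) and comes back at pyranone 10. The lithium enolate of 4 (LiN(SiMe3)2, THF, −78 °C) is added to 6 and quenched cold to give 5-[2,4-bis(benzyloxy)-5-methoxyphenyl]-4-(benzyloxy)-1-(dimethylamino)-5-hydroxy-2-(phenylsulfonyl)pent-1-en-3-one F4 as a diastereomer mixture. Dess–Martin periodinane in CH2Cl2 oxidises the carbinol to diketone 9, which closes to 10 with 3 M HCl as in step 6.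

Step 8. Deprotonation and silylation may be unselective (C-silylation, or self-condensation of the dienolate with unreacted ester), and the ketene acetal may hydrolyse back to the enoate on isolation. The fallback avoids the enol methyl ether altogether. It sets out from keto ester 11 and comes back at 17. Me3SiCl/Et3N should give methyl 4-methoxy-3-(trimethylsilyloxy)but-2-enoate F5. LiN(iPr)2 then Me3SiCl should give the Chan-type diene 1,4-dimethoxy-1,3-bis(trimethylsilyloxy)buta-1,3-diene F6. Under the conditions of step 9, F6 and 10 should give the 7-silyloxy analogue of the cycloadduct F7, and after the same eliminations the 5,7-bis(trimethylsilyl) ether F8, neither of which is isolated. Acidic work-up should give 3-(benzyloxy)-2-[2,4-bis(benzyloxy)-5-methoxyphenyl]-5,7-dihydroxy-8-methoxy-4H-chromen-4-one F9. Its unchelated, more acidic 7-hydroxyl is then methylated selectively (MeI 1.1 equiv, K2CO3, acetone, rt) to give 17.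

Further compounds
F1 | step 9 | (E)-3-[2,4-bis(benzyloxy)-5-methoxyphenyl]-1-(2-hydroxy-3,4,6-trimethoxyphenyl)prop-2-en-1-one | COc1cc(/C=C/C(=O)c2c(O)c(OC)c(OC)cc2OC)c(OCc2ccccc2)cc1OCc1ccccc1
F2 | step 9 | 2-[2,4-bis(benzyloxy)-5-methoxyphenyl]-5,7,8-trimethoxy-4H-chromen-4-one | COc1cc(-c2cc(=O)c3c(OC)cc(OC)c(OC)c3o2)c(OCc2ccccc2)cc1OCc1ccccc1
F3 | step 9 | 2-[2,4-bis(benzyloxy)-5-methoxyphenyl]-3-hydroxy-5,7,8-trimethoxy-4H-chromen-4-one | COc1cc(-c2oc3c(OC)c(OC)cc(OC)c3c(=O)c2O)c(OCc2ccccc2)cc1OCc1ccccc1
F4 | step 6 | 5-[2,4-bis(benzyloxy)-5-methoxyphenyl]-4-(benzyloxy)-1-(dimethylamino)-5-hydroxy-2-(phenylsulfonyl)pent-1-en-3-one (diastereomer mixture) | CN(C)C=C(C(=O)C(OCc1ccccc1)C(O)c1cc(OC)c(OCc2ccccc2)cc1OCc1ccccc1)S(=O)(=O)c1ccccc1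
F5 | step 8 | methyl 4-methoxy-3-(trimethylsilyloxy)but-2-enoate (geometry not controlled) | COCC(O[Si](C)(C)C)=CC(=O)OC
F6 | step 8 | 1,4-dimethoxy-1,3-bis(trimethylsilyloxy)buta-1,3-diene (geometry not controlled) | COC=C(O[Si](C)(C)C)C=C(OC)O[Si](C)(C)C
F7 | step 8 | 3-(benzyloxy)-2-[2,4-bis(benzyloxy)-5-methoxyphenyl]-5,8-dimethoxy-4a-(phenylsulfonyl)-5,7-bis(trimethylsilyloxy)-4a,5,8,8a-tetrahydro-4H-chromen-4-one (diastereomer mixture, not isolated) | COc1cc(C2=C(OCc3ccccc3)C(=O)C3(S(=O)(=O)c4ccccc4)C(OC)(O[Si](C)(C)C)C=C(O[Si](C)(C)C)C(OC)C3O2)c(OCc2ccccc2)cc1OCc1ccccc1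
F8 | step 8 | 3-(benzyloxy)-2-[2,4-bis(benzyloxy)-5-methoxyphenyl]-8-methoxy-5,7-bis(trimethylsilyloxy)-4H-chromen-4-one (not isolated) | COc1cc(-c2oc3c(OC)c(O[Si](C)(C)C)cc(O[Si](C)(C)C)c3c(=O)c2OCc2ccccc2)c(OCc2ccccc2)cc1OCc1ccccc1
F9 | step 8 | 3-(benzyloxy)-2-[2,4-bis(benzyloxy)-5-methoxyphenyl]-5,7-dihydroxy-8-methoxy-4H-chromen-4-one | COc1cc(-c2oc3c(OC)c(O)cc(O)c3c(=O)c2OCc2ccccc2)c(OCc2ccccc2)cc1OCc1ccccc1
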